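## Analysis of the target

The target 47 is a briarane. A cyclohexene (ring A: C1, C10, C11, C12, C13, C14) is fused through C1–C10 to a ten-membered carbocycle (C1–C10), and a γ-lactone (C7–O–C19(=O)–C17–C8) is fused to that ring at C7–C8. It has nine stereocentres, (1R,2S,4R,7S,8S,9S,10S,14S,17R), two of them fully substituted (quaternary C1 with the C15 methyl, tertiary carbinol C8), and a Z C5=C6 olefin. On ring A the C15 methyl and the C9 branch lie on one face (β); the C14 acetate, H10 and the C2 branch lie on the other (α). Six stereocentres form the contiguous array C7–C8–C9–C10–C1–C2, with C14 and C17 beside it and C4 alone across the olefin. Four acetates (C2, C9, C14, C16) sit next to two free hydroxyls (allylic C4–OH, tertiary C8–OH), so acyl migration, dehydration or retro-aldol cleavage of the β-hydroxy lactone, and ionisation at the allylic C4 and C16 oxygens limit what can be done late. The hard parts are the medium ring, the crowded C8–C9–C10–C1 sector and the differentiation of six oxygen functions. The strategy rests on the C4–C5=C6–C7 unit: the C4 hydroxyl and the C7 lactone oxygen flank a Z olefin, a 2-ene-1,4-diol, which is the reduced form of the 4,7-endoperoxide of a ring diene C4=C5–C6=C7.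

## Retrosynthetic reasoning

**C4–O.** A [4+2] adduct carries both new C–O bonds on one face, whereas 47 has the C4 and C7 oxygens on opposite faces. The last bond cut is therefore C4–O: 47 comes from chloroacetate 46 by selective deacylation, and 46 from the 4-epimeric alcohol 45 by Mitsunobu inversion. In 45 the C4 hydroxyl is the only free secondary alcohol (C8 is tertiary), so nothing has to be protected.

**Lactone C19–O7.** 45 is opened to hydroxy acid 44 and further to the tert-butyl ester diol 43. The C7–O bond is not touched, so C7 is retained. With C9 acetylated, only the C7 hydroxyl can reach C19 through a five-membered ring (C4 would give an eight-membered, C8 a four-membered ring).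

**C4–O and C7–O together (key disconnection).** The cis-diol 43 is the O–O reduction product of endoperoxide 42, and 42 is the photooxygenation adduct of diene 41. Cutting here removes two stereocentres, the olefin geometry and a bridging ring in one operation. The precursor then needs only a conjugated diene next to the C8 carbinol. The forward step has to add oxygen across C4 and C7 on the face of the C8 hydroxyl and faster than the ene reaction at C11=C12.

**Acetates.** 41 comes from tetraol 40 and this from the tetrakis-silyl ether 39. All four secondary or primary oxygens can share one protecting group because the tertiary C8 hydroxyl does not acetylate under mild conditions. C19 is held as a tert-butyl ester, because a simple alkyl ester would close a γ-lactone onto the free C9 hydroxyl of 40.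

**C5–C6.** The ten-membered ring of 39 is opened between the two olefins to the seco compound 38 (intramolecular Stille coupling forward). The unhindered cis-disubstituted stannane is placed at C6 and the trisubstituted iodide at C5, so that transmetalation is not slowed by an α-branched stannane.

**C8–C17 and C7–C8.** The tertiary carbinol 38 is cut to the tert-butyl ester 37 (as its enolate) and the (Z)-stannyl enone 36 (aldol addition). 36 is cut at C7–C8 to Weinreb amide 32 and distannane 35, itself from 33 and 34. The aldol is placed last so that the C9 silyloxy group controls C8 and the enolate geometry controls C17.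

**C9–C10.** Amide 32 comes from acid 30, and 30 from allylic ester 27 by Ireland–Claisen rearrangement (27 from alcohol 24 and acid 25). This is the most congested bond of the molecule, next to quaternary C1, and an intramolecular [3,3] shift is the safest way to make it. It also sets C10 by chirality transfer from C12, sets C9, and moves the olefin to C11=C12.

**Ring A transposition.** Alcohol 24 comes from epoxy ketone 22 (Wharton transposition), 22 from enone 21, and 21 from ketone 19 through its methylated form 20. The C10 carbonyl of 19 thus ends as the C10 methine, and C20 is introduced by enolate alkylation.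

**C4=C5 and C2–C3.** Ketone 19 is traced through 18 and 17 to iodo-enoate 16, which is cut at C4=C5 to aldehyde 14 and phosphorane 15 (Wittig olefination with α-iodination; fixes the alkenyl iodide geometry). 14 comes through 12 from homoallylic alcohol 11, which is cut at C2–C3 to aldehyde 8 and allylborane 9 (reagent-controlled allylation sets C2).

**Ring A.** Aldehyde 8 comes from 6, 5 and 4 by degradation of an allyl group to a formyl group. 4 is the product of enantiotopic-group-selective reduction of the achiral dione 3, made from 1 and 2. This one early step sets C1 and C14 in absolute terms.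

## Alternatives that were turned down

**Alternative 1:** Here the ten-membered ring is not closed but released from a decalin: C6–C7 is formed while the C4–C9 bond of the bicycle breaks. In the forward sense a potassium alkoxide (KH, 18-crown-6) of a 1,2-divinyl carbinol undergoes an anionic oxy-Cope shift, and the C4 enolate is silylated with Me3SiCl to give the silyl enol ether A1. In its favour, a sigmatropic ring expansion avoids the end-to-end closure of a medium ring and is more dependable than the ring closure of the chosen route; a chair transition state also passes the decalin stereochemistry into a defined E olefin. Against it, A1 has C6 and C7 as methylenes, an unoxygenated C8=C9 olefin and C19 as a protected primary alcohol. The C7 oxygen, the C8 hydroxyl, the C9 acetate, the Z C5=C6 olefin, the C4 configuration and the C19 oxidation level would all have to be added afterwards on a flexible ten-membered ring with little facial bias. The chosen route sets C8, C9 and C17 before the ring exists and delivers C4–O, C7–O and the Z olefin in one step, at the cost of a harder ring closure.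

**Alternative 2:** The cut is at C7–C8 together with the lactone C–O bond. Forward, SmI2 (samarium diiodide, divalent samarium) would reduce a C7 enal to its ketyl, couple it with the C8 ketone of a β-keto ester, and the C7 alkoxide would lactonise onto C19 to give A2. This is the most convergent plan: ring, two stereocentres and the lactone form together, and A2 is only protecting-group steps away from 47, which beats the four-step end game of the chosen route. Against it: the ketyl of an enal is an allylic radical anion, so coupling at C5 and loss of the Z geometry compete. The C8 ketone carries an α-silyloxy group at C9, a motif that SmI2 tends to cleave reductively. The β-keto ester leaves C17 epimerisable. Nothing in the substrate decides which C7/C8 diol diastereomer forms in a ten-membered transition state. The chosen route fixes C8 and C17 by an open-chain aldol and C7 by a concerted cycloaddition directed by the C8 hydroxyl; the olefin geometry is enforced by the dioxene ring. It pays for this with a C4 inversion.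

**Alternative 3:** Ring A is formed last by cutting C1–C10 back to a fourteen-membered macrocycle. Forward, Me2AlCl would open an E-1,2-epoxide at tertiary C1, C10 of an E C10=C11 olefin would attack with inversion and H12 would be lost, giving A3. It is biomimetic and sets quaternary C1, C10 and the C2 hydroxyl in one event, which is more elegant than the stepwise ring A construction used here. Against it: the macrocycle would already carry the lactone, the tertiary C8 hydroxyl, the C9 and allylic C16 acetates and the C4 silyl ether, all Lewis-basic or ionisable toward Me2AlCl. The C11 cation must lose H12 rather than a C20 hydrogen or undergo a hydride shift. The C1/C10 configuration depends on how the macrocycle folds. Making that macrocycle would take as many steps as the whole chosen route, and the riskiest step would come last. The chosen route sets C1 and C14 in its second step from a cheap dione and sets C10 by suprafacial chirality transfer.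

Key step: step 26

**Remarks on the chemistry.**
- Locants are those of the briarane skeleton throughout; β is the face of ring A that carries the C15 methyl. TBS = tert-butyldimethylsilyl.
- C2, C9, C10 and C14 are S and C17 is R in every compound that contains them. The descriptors of C1 and C8 change with the substituents although their geometry does not, so these centres are described by reference to earlier compounds.
- In diene 41 both ring olefins are cis within the ring. By the sequence rule this is 4E,6Z, because C16 outranks C6 on C5.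
- C19 is carried as a tert-butyl ester up to step 28, for the reason given under "Acetates".
- Compounds 9, 15, 25, 34 and 37 are taken to be commercial.

## Steps

Step 1
Reactants: 1 2-methylcyclohexane-1,3-dione; 2 allyl bromide
Product: 3 2-methyl-2-(prop-2-en-1-yl)cyclohexane-1,3-dione
Conditions: NaOH (1 M aq.), rt
Reagents that add atoms: none
Why: C-alkylation (SN2) of the stabilised 1,3-dione enolate in water, where carbon alkylation dominates; the product is achiral.

Step 2
Reactants: 3 2-methyl-2-(prop-2-en-1-yl)cyclohexane-1,3-dione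
Product: 4 (2S,3S)-3-hydroxy-2-methyl-2-(prop-2-en-1-yl)cyclohexan-1-one
Conditions: baker's yeast (Saccharomyces cerevisiae), sucrose, H2O, 30 °C
Reagents that add atoms: none
Why: Enzymatic enantiotopic-group-selective ketone reduction of a 2,2-disubstituted 1,3-dione; it should set C14 (S) and with it quaternary C1, hydroxyl cis to the allyl group and trans to the methyl.

Step 3
Reactants: 4 (2S,3S)-3-hydroxy-2-methyl-2-(prop-2-en-1-yl)cyclohexan-1-one
Product: 5 (2S,3S)-3-(tert-butyldimethylsilyloxy)-2-methyl-2-(prop-2-en-1-yl)cyclohexan-1-one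
Conditions: TBSOTf, 2,6-lutidine, CH2Cl2, −78 → 0 °C
Reagents that add atoms: tert-butyldimethylsilyl trifluoromethanesulfonate, CC(C)(C)[Si](C)(C)OS(=O)(=O)C(F)(F)F
Why: Silylation of a hindered secondary alcohol with the silyl triflate; it blocks retro-aldol cleavage of the β-hydroxy ketone in later steps.

Step 4
Reactants: 5 (2S,3S)-3-(tert-butyldimethylsilyloxy)-2-methyl-2-(prop-2-en-1-yl)cyclohexan-1-one
Product: 6 (2S,3S)-3-(tert-butyldimethylsilyloxy)-2-methyl-2-[(E)-prop-1-en-1-yl]cyclohexan-1-one
Conditions: RuHCl(CO)(PPh3)3 (cat.), toluene, 80 °C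
Reagents that add atoms: none
Why: Metal-hydride olefin isomerisation (addition–elimination) to the more stable internal alkene; the quaternary centre stops further migration, and the E/Z ratio does not matter because the olefin is cleaved next.

Step 5
Reactants: 6 (2S,3S)-3-(tert-butyldimethylsilyloxy)-2-methyl-2-[(E)-prop-1-en-1-yl]cyclohexan-1-one
Product: 8 (1R,2S)-2-(tert-butyldimethylsilyloxy)-1-methyl-6-oxocyclohexane-1-carbaldehyde, via propenyl ozonide 7 (not isolated)
Conditions: O3, CH2Cl2, −78 °C; then PPh3, −78 °C → rt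
Reagents that add atoms: ozone, [O-][O+]=O
Why: Ozonolysis with reductive work-up turns the propenyl group into the C2 aldehyde; the 2-formyl ketone has no enolisable hydrogen between the carbonyls and is used at once.

Step 6
Reactants: 8 (1R,2S)-2-(tert-butyldimethylsilyloxy)-1-methyl-6-oxocyclohexane-1-carbaldehyde; 9 (−)-B-allyldiisopinocampheylborane
Product: 11 (2S,3S)-3-(tert-butyldimethylsilyloxy)-2-[(1S)-1-hydroxybut-3-en-1-yl]-2-methylcyclohexan-1-one, via allylboration borinate 10 (not isolated)
Conditions: Et2O, −78 °C; then HOCH2CH2NH2, rt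
Reagents that add atoms: none
Why: Brown allylboration through a chair six-membered transition state; the borane from (+)-α-pinene should deliver allyl to the Si face of the aldehyde and give (2S). The aldehyde reacts far faster than the ketone, and the dipole-opposed conformer of the keto aldehyde exposes the same face on the side of the C15 methyl (matched case).

Step 7
Reactants: 11 (2S,3S)-3-(tert-butyldimethylsilyloxy)-2-[(1S)-1-hydroxybut-3-en-1-yl]-2-methylcyclohexan-1-one
Product: 12 (3S)-3-(TBSO)-2-[(1S)-1-(TBSO)but-3-en-1-yl]-2-methylcyclohexan-1-one (quaternary centre as in 11)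
Conditions: TBSOTf, 2,6-lutidine, CH2Cl2, −78 → 0 °C
Reagents that add atoms: tert-butyldimethylsilyl trifluoromethanesulfonate, CC(C)(C)[Si](C)(C)OS(=O)(=O)C(F)(F)F
Why: Silylation of the neopentyl-type C2 hydroxyl; it removes the retro-aldol pathway of the β-hydroxy ketone.

Step 8
Reactants: 12 (3S)-3-(TBSO)-2-[(1S)-1-(TBSO)but-3-en-1-yl]-2-methylcyclohexan-1-one
Product: 14 (3S)-3-(TBSO)-3-[(2S)-2-(TBSO)-1-methyl-6-oxocyclohexyl]propanal, via vinyl ozonide 13 (not isolated)
Conditions: O3, CH2Cl2, −78 °C; then PPh3, −78 °C → rt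
Reagents that add atoms: ozone, [O-][O+]=O
Why: Ozonolysis of the only olefin gives the C4 aldehyde; the work-up is neutral, so the β-silyloxy aldehyde does not eliminate.

Step 9
Reactants: 14 (3S)-3-(TBSO)-3-[(2S)-2-(TBSO)-1-methyl-6-oxocyclohexyl]propanal; 15 ethyl (triphenylphosphoranylidene)acetate
Product: 16 ethyl (2Z,5S)-5-(TBSO)-5-[(2S)-2-(TBSO)-1-methyl-6-oxocyclohexyl]-2-iodopent-2-enoate
Conditions: 15, N-iodosuccinimide, CH2Cl2, −20 °C; then 14, −20 °C → rt
Reagents that add atoms: N-iodosuccinimide, O=C1CCC(=O)N1I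
Why: Wittig olefination with the stabilised ylide iodinated in the flask; as with stabilised ylides in general the ester ends trans to C3, so iodine is cis to C3 (Z), the geometry needed for the ring-cis C4=C5 bond. The aldehyde reacts, the ketone does not.

Step 10
Reactants: 16 ethyl (2Z,5S)-5-(TBSO)-5-[(2S)-2-(TBSO)-1-methyl-6-oxocyclohexyl]-2-iodopent-2-enoate
Product: 17 (2Z,5S)-5-(TBSO)-5-[(2S)-2-(TBSO)-6-hydroxy-1-methylcyclohexyl]-2-iodopent-2-en-1-ol (both C10 epimers)
Conditions: iBu2AlH, CH2Cl2, −78 → 0 °C; KNaC4H4O6 (aq.)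
Reagents that add atoms: none
Why: 1,2-Reduction of the enoate to the C16 allylic alcohol by the aluminium hydride; the C10 ketone is reduced as well, which is accepted and reversed in step 12. The alkenyl iodide is inert at low temperature.

Step 11
Reactants: 17 (2Z,5S)-5-(TBSO)-5-[(2S)-2-(TBSO)-6-hydroxy-1-methylcyclohexyl]-2-iodopent-2-en-1-ol
Product: 18 16-O-TBS ether of 17 (free C10 alcohol, both epimers)
Conditions: TBSCl, imidazole, CH2Cl2, 0 °C
Reagents that add atoms: tert-butyldimethylsilyl chloride, CC(C)(C)[Si](C)(C)Cl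
Why: Selective silylation of the primary allylic hydroxyl; the secondary C10 hydroxyl next to quaternary C1 is much slower.

Step 12
Reactants: 18 16-O-TBS ether of 17
Product: 19 (3S)-3-(TBSO)-2-[(1S,3Z)-1,5-bis(TBSO)-4-iodopent-3-en-1-yl]-2-methylcyclohexan-1-one (quaternary centre as in 11)
Conditions: Dess–Martin periodinane, NaHCO3, CH2Cl2, rt
Reagents that add atoms: none
Why: Dess–Martin oxidation returns the C10 ketone and erases the C10 epimer mixture; silyl ethers and the alkenyl iodide are unaffected.

Step 13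
Reactants: 19 (3S)-3-(TBSO)-2-[(1S,3Z)-1,5-bis(TBSO)-4-iodopent-3-en-1-yl]-2-methylcyclohexan-1-one
Product: 20 (3S)-3-(TBSO)-2-[(1S,3Z)-1,5-bis(TBSO)-4-iodopent-3-en-1-yl]-2,6-dimethylcyclohexan-1-one (both C11 epimers)
Conditions: LiN(iPr)2, THF, −78 °C; MeI, −78 → −30 °C
Reagents that add atoms: iodomethane, CI
Why: Kinetic enolate alkylation; only C11 carries α-hydrogens because C1 is quaternary, so C20 can only enter at C11, and the C11 configuration is lost in the next step.

Step 14
Reactants: 20 (3S)-3-(TBSO)-2-[(1S,3Z)-1,5-bis(TBSO)-4-iodopent-3-en-1-yl]-2,6-dimethylcyclohexan-1-one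
Product: 21 (5S)-5-(TBSO)-6-[(1S,3Z)-1,5-bis(TBSO)-4-iodopent-3-en-1-yl]-2,6-dimethylcyclohex-2-en-1-one
Conditions: IBX, DMSO, 65 °C
Reagents that add atoms: none
Why: IBX-mediated α,β-dehydrogenation of the ketone through its enol; the endocyclic trisubstituted enone C11=C12 is the expected product, and a palladium-based dehydrogenation is avoided because of the alkenyl iodide.

Step 15
Reactants: 21 (5S)-5-(TBSO)-6-[(1S,3Z)-1,5-bis(TBSO)-4-iodopent-3-en-1-yl]-2,6-dimethylcyclohex-2-en-1-one
Product: 22 11β,12β-epoxide of 21 (oxirane on the face of the C15 methyl and trans to the C14 silyloxy group)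
Conditions: H2O2 (30% aq.), NaOH (cat.), MeOH, 0 °C
Reagents that add atoms: hydrogen peroxide, OO
Why: Weitz–Scheffer nucleophilic epoxidation; hydroperoxide should add axially to C12 trans to the C14 substituent, as in conjugate additions to 5-substituted cyclohexenones, which places the oxirane on the β face.

Step 16
Reactants: 22 11β,12β-epoxide of 21
Product: 24 (5S)-5-(TBSO)-4-[(1S,3Z)-1,5-bis(TBSO)-4-iodopent-3-en-1-yl]-2,4-dimethylcyclohex-2-en-1-ol (C12 hydroxyl β), via epoxy hydrazone 23 (not isolated)
Conditions: N2H4·H2O, AcOH (cat.), MeOH, 0 °C → rt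
Reagents that add atoms: none
Why: Wharton transposition: the hydrazone opens the epoxide and the alkenyl diazene loses N2, placing the olefin at C10=C11; the C12–O bond is not broken, so the hydroxyl stays β.

Step 17
Reactants: 24 (5S)-5-(TBSO)-4-[(1S,3Z)-1,5-bis(TBSO)-4-iodopent-3-en-1-yl]-2,4-dimethylcyclohex-2-en-1-ol; 25 (tert-butyldimethylsilyloxy)acetic acid
Product: 27 (tert-butyldimethylsilyloxy)acetate ester of 24, via O-acylisourea 26 (not isolated)
Conditions: DCC, DMAP (cat.), CH2Cl2, 0 °C → rt
Reagents that add atoms: none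
Why: Steglich esterification of the secondary allylic alcohol with retention at C12; it brings in C8, C9 and the C9 oxygen.

Step 18
Reactants: 27 (tert-butyldimethylsilyloxy)acetate ester of 24
Product: 30 (2S)-2-(TBSO)-2-[(1S,5S)-5-(TBSO)-6-[(1S,3Z)-1,5-bis(TBSO)-4-iodopent-3-en-1-yl]-2,6-dimethylcyclohex-2-en-1-yl]acetic acid (C9 branch β), via silyl ketene acetal 28 (not isolated), via trimethylsilyl ester 29 (not isolated)
Conditions: LiN(iPr)2, Me3SiCl, Et3N, THF, −78 → 60 °C; then HCl (1 M aq.)
Reagents that add atoms: none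
Why: Ireland–Claisen rearrangement: the [3,3] shift delivers C9 suprafacially to C10 on the β face, the face of the C12 oxygen, and moves the olefin to C11=C12. C9 should be set because either ketene acetal geometry reacts through the transition state that keeps the silyloxy group away from C1 and its methyl (chair for E, boat for Z), and both give the same (9S) acid.

Step 19
Reactants: 30 (9S,10S) α-silyloxy acid
Product: 32 N-methoxy-N-methylamide of 30, via acyl imidazolide 31 (not isolated)
Conditions: 1,1'-carbonyldiimidazole, CH2Cl2, rt; then MeNH(OMe)·HCl, rt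
Reagents that add atoms: N,O-dimethylhydroxylamine hydrochloride, CNOC.Cl
Why: Amide formation through the acyl imidazolide under non-basic conditions, so the α-silyloxy stereocentre C9 is not epimerised.

Step 20
Reactants: 33 acetylene; 34 hexamethyldistannane
Product: 35 (Z)-1,2-bis(trimethylstannyl)ethene
Conditions: Pd(PPh3)4 (cat.), 1,4-dioxane, 60 °C
Reagents that add atoms: none
Why: Palladium-catalysed syn addition of the Sn–Sn bond across the alkyne gives the cis-distannyl alkene, the source of C6 and C7 with the Z geometry already fixed.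

Step 21
Reactants: 32 N-methoxy-N-methylamide of 30; 35 (Z)-1,2-bis(trimethylstannyl)ethene
Product: 36 (1Z,4S)-4-(TBSO)-4-[ring A as in 30]-1-(trimethylstannyl)but-1-en-3-one
Conditions: 35, MeLi, THF, −78 °C; MgBr2·OEt2; then 32, −78 → 0 °C; NH4Cl (aq.)
Reagents that add atoms: none
Why: Tin–lithium exchange gives the configurationally stable cis-stannylvinyl anion; as the Grignard reagent it does not exchange with the alkenyl iodide and acylates the Weinreb amide once, the chelated tetrahedral adduct preventing over-addition.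

Step 22
Reactants: 36 (Z)-β-stannyl enone; 37 tert-butyl propanoate
Product: 38 tert-butyl (2R,3S,4Z)-3-hydroxy-2-methyl-3-[(S)-(TBSO)(ring A as in 30)methyl]-5-(trimethylstannyl)pent-4-enoate (seco precursor)
Conditions: 37, LiN(iPr)2, THF–DMPU (4:1), −78 °C; then 36, −78 °C; AcOH
Reagents that add atoms: none
Why: Kinetic 1,2-aldol addition of the lithium (Z)-enolate to the ketone. C8 should follow Cornforth/polar Felkin–Anh attack anti to the non-chelating C9 silyloxy group and past H9. C17 should follow a chair Zimmerman–Traxler transition state with the branched C9 group equatorial and the vinyl group axial, which places the methyl cis to C9 in the six-membered array as 47 requires.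

Step 23
Reactants: 38 seco precursor (C5 iodide, C6 stannane)
Product: 39 ten-membered ring-cis,cis 4,6-diene with 8-hydroxy, 2,9,14,16-tetrakis(TBSO) groups and the C19 tert-butyl ester
Conditions: Pd2(dba)3 (cat.), AsPh3, DMF, 0.002 M, rt → 45 °C
Reagents that add atoms: none
Why: Intramolecular Stille coupling: oxidative addition at the C5 iodide, transmetalation of the unhindered cis-alkenyl trimethylstannane and reductive elimination form C5–C6 with retention at both olefins; high dilution favours the ten-membered ring over oligomers.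

Step 24
Reactants: 39 ten-membered diene tetrakis-silyl ether
Product: 40 2,9,14,16-tetraol of 39 (8-hydroxyl and tert-butyl ester unchanged)
Conditions: HF·pyridine, pyridine, THF, 0 °C → rt
Reagents that add atoms: none
Why: Buffered fluoride cleavage of all four silyl ethers; the tert-butyl ester is too hindered to lactonise onto the free C9 hydroxyl, and the buffer protects the tertiary dienyl carbinol.

Step 25
Reactants: 40 tetraol
Product: 41 2,9,14,16-tetraacetate: ring-cis,cis 4,6-diene with the C8 carbinol and the C19 tert-butyl ester (key-step precursor)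
Conditions: Ac2O, pyridine, DMAP (cat.), CH2Cl2, 0 °C → rt
Reagents that add atoms: acetic anhydride, CC(=O)OC(C)=O
Why: Acetylation of the three secondary and one primary hydroxyls; the tertiary C8 hydroxyl should remain free under these conditions, which gives the acetate pattern of 47 in one step.

Step 26
Reactants: 41 tetraacetate diene
Product: 42 (4S,7S)-4,7-endoperoxide with both oxygens on the face of the C8 hydroxyl and a Z C5=C6 olefin
Conditions: O2, hν (visible), tetraphenylporphyrin (cat.), CH2Cl2, −40 °C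
Reagents that add atoms: dioxygen, O=O
Why: Singlet oxygen, formed by energy transfer from the excited sensitiser, adds suprafacially across C4 and C7 of the s-cis diene in a [4+2] cycloaddition, forming both C–O bonds in one step. The closest known reaction type is the photooxygenation of cyclic 1,3-dienes to bicyclic endoperoxides, which are then reduced to cis-2-ene-1,4-diols. The six-membered 3,6-dihydro-1,2-dioxine ring is closed by this cycloaddition and bridges C4 and C7 of the ten-membered ring; the C5=C6 bond left inside it can only be Z. C7 is set by the face of attack, which the allylic C8 hydroxyl should direct by hydrogen bonding to the incoming oxygen in the non-polar medium. C4 is then fixed relative to C7 because the addition is suprafacial (both oxygens cis). The step needs chemoselectivity for the diene over the ene reaction at the trisubstituted C11=C12 olefin. This is helped by the lower enthalpic barrier of the cycloaddition at −40 °C, by the hydrogen-bond assistance at the diene, and by the crowding of C11=C12 between C10 and the C20 methyl. The acetates, the tert-butyl ester and the tertiary alcohol are inert to singlet oxygen.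

Step 27
Reactants: 42 4,7-endoperoxide
Product: 43 (4S,7S)-4,7-dihydroxy-(5Z)-ene (cis-diol) with the C19 tert-butyl ester
Conditions: thiourea, MeOH, rt
Reagents that add atoms: none
Why: Thiourea reduction of the O–O bond of a dialkyl peroxide gives the cis-2-ene-1,4-diol without touching the C–O bonds, the olefin or the esters.

Step 28
Reactants: 43 cis-diol tert-butyl ester
Product: 45 4-epi-47 (γ-lactone closed at O7; C4 hydroxyl cis to the C7 oxygen), via hydroxy acid 44 (not isolated)
Conditions: CF3CO2H, CH2Cl2, 0 °C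
Reagents that add atoms: none
Why: Acidolysis of the tert-butyl ester and acid-catalysed γ-lactonisation; only the C7 hydroxyl can form a five-membered ring because C9 is acetylated, and C7 keeps its configuration since its C–O bond is not broken.

Step 29
Reactants: 45 4-epi-47
Product: 46 4-O-chloroacetyl derivative of 47 (C4 inverted to R)
Conditions: ClCH2CO2H, PPh3, iPrO2CN=NCO2iPr, THF, 0 °C → rt
Reagents that add atoms: chloroacetic acid, OC(=O)CCl
Why: Mitsunobu reaction: SN2 displacement of the activated secondary allylic C4 oxygen by the acidic carboxylate, with inversion; the tertiary C8 hydroxyl does not react, and SN2′ attack at C6 is disfavoured next to the lactone-bearing C7.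

Step 30
Reactants: 46 4-O-chloroacetyl derivative
Product: 47 target CNP0226727.2, (1R,2S,4R,5Z,7S,8S,9S,10S,14S,17R)
Conditions: thiourea, NaHCO3, EtOH, 50 °C
Reagents that add atoms: none
Why: Selective dechloroacetylation: S-alkylation of thiourea and cyclisation release the C4 hydroxyl, while the four acetates and the lactone are left intact.

## Compound list

1 | 2-methylcyclohexane-1,3-dione | CC1C(=O)CCCC1=O | starting material
2 | allyl bromide (3-bromoprop-1-ene) | C=CCBr | starting material
3 | 2-methyl-2-(prop-2-en-1-yl)cyclohexane-1,3-dione | C=CCC1(C)C(=O)CCCC1=O | intermediate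
4 | (2S,3S)-3-hydroxy-2-methyl-2-(prop-2-en-1-yl)cyclohexan-1-one | O=C1CCC[C@H](O)[C@]1(C)CC=C | intermediate
5 | (2S,3S)-3-(tert-butyldimethylsilyloxy)-2-methyl-2-(prop-2-en-1-yl)cyclohexan-1-one | O=C1CCC[C@H](O[Si](C)(C)C(C)(C)C)[C@]1(C)CC=C | intermediate
6 | (2S,3S)-3-(tert-butyldimethylsilyloxy)-2-methyl-2-[(E)-prop-1-en-1-yl]cyclohexan-1-one | O=C1CCC[C@H](O[Si](C)(C)C(C)(C)C)[C@]1(C)/C=C/C | intermediate
7 | propenyl ozonide of 6 (3-methyl-1,2,4-trioxolan-5-yl in place of the propenyl group) | O=C1CCC[C@H](O[Si](C)(C)C(C)(C)C)[C@]1(C)C1OOC(C)O1 | intermediate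
8 | (1R,2S)-2-(tert-butyldimethylsilyloxy)-1-methyl-6-oxocyclohexane-1-carbaldehyde | O=C1CCC[C@H](O[Si](C)(C)C(C)(C)C)[C@]1(C)C=O | intermediate
9 | (−)-B-allyldiisopinocampheylborane | C=CCB([C@@H]1C[C@@H]2C[C@H]([C@H]1C)C2(C)C)[C@@H]1C[C@@H]2C[C@H]([C@H]1C)C2(C)C | starting material
10 | O-diisopinocampheylboryl derivative of 11 (allylboration borinate) | O=C1CCC[C@H](O[Si](C)(C)C(C)(C)C)[C@]1(C)[C@@H](OB([C@@H]2C[C@@H]3C[C@H]([C@H]2C)C3(C)C)[C@@H]2C[C@@H]3C[C@H]([C@H]2C)C3(C)C)CC=C | intermediate
11 | (2S,3S)-3-(tert-butyldimethylsilyloxy)-2-[(1S)-1-hydroxybut-3-en-1-yl]-2-methylcyclohexan-1-one | O=C1CCC[C@H](O[Si](C)(C)C(C)(C)C)[C@]1(C)[C@@H](O)CC=C | intermediate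
12 | (3S)-3-(TBSO)-2-[(1S)-1-(TBSO)but-3-en-1-yl]-2-methylcyclohexan-1-one (quaternary centre as in 11) | O=C1CCC[C@H](O[Si](C)(C)C(C)(C)C)[C@]1(C)[C@@H](O[Si](C)(C)C(C)(C)C)CC=C | intermediate
13 | vinyl ozonide of 12 (1,2,4-trioxolan-3-yl in place of the vinyl group) | O=C1CCC[C@H](O[Si](C)(C)C(C)(C)C)[C@]1(C)[C@@H](O[Si](C)(C)C(C)(C)C)CC1OOCO1 | intermediate
14 | (3S)-3-(TBSO)-3-[(2S)-2-(TBSO)-1-methyl-6-oxocyclohexyl]propanal (C4 aldehyde) | O=C1CCC[C@H](O[Si](C)(C)C(C)(C)C)[C@]1(C)[C@@H](O[Si](C)(C)C(C)(C)C)CC=O | intermediate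
15 | ethyl (triphenylphosphoranylidene)acetate | CCOC(=O)C=P(c1ccccc1)(c1ccccc1)c1ccccc1 | starting material
16 | ethyl (2Z,5S)-5-(TBSO)-5-[(2S)-2-(TBSO)-1-methyl-6-oxocyclohexyl]-2-iodopent-2-enoate | O=C1CCC[C@H](O[Si](C)(C)C(C)(C)C)[C@]1(C)[C@@H](O[Si](C)(C)C(C)(C)C)C/C=C(\I)C(=O)OCC | intermediate
17 | (2Z,5S)-5-(TBSO)-5-[(2S)-2-(TBSO)-6-hydroxy-1-methylcyclohexyl]-2-iodopent-2-en-1-ol (both C10 epimers) | OC1CCC[C@H](O[Si](C)(C)C(C)(C)C)[C@]1(C)[C@@H](O[Si](C)(C)C(C)(C)C)C/C=C(\I)CO | intermediate
18 | 16-O-TBS ether of 17 (free C10 alcohol, both epimers) | OC1CCC[C@H](O[Si](C)(C)C(C)(C)C)[C@]1(C)[C@@H](O[Si](C)(C)C(C)(C)C)C/C=C(\I)CO[Si](C)(C)C(C)(C)C | intermediate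
19 | (3S)-3-(TBSO)-2-[(1S,3Z)-1,5-bis(TBSO)-4-iodopent-3-en-1-yl]-2-methylcyclohexan-1-one | O=C1CCC[C@H](O[Si](C)(C)C(C)(C)C)[C@]1(C)[C@@H](O[Si](C)(C)C(C)(C)C)C/C=C(\I)CO[Si](C)(C)C(C)(C)C | intermediate
20 | (3S)-3-(TBSO)-2-[(1S,3Z)-1,5-bis(TBSO)-4-iodopent-3-en-1-yl]-2,6-dimethylcyclohexan-1-one (both C11 epimers) | O=C1C(C)CC[C@H](O[Si](C)(C)C(C)(C)C)[C@]1(C)[C@@H](O[Si](C)(C)C(C)(C)C)C/C=C(\I)CO[Si](C)(C)C(C)(C)C | intermediate
21 | (5S)-5-(TBSO)-6-[(1S,3Z)-1,5-bis(TBSO)-4-iodopent-3-en-1-yl]-2,6-dimethylcyclohex-2-en-1-one | O=C1C(C)=CC[C@H](O[Si](C)(C)C(C)(C)C)[C@]1(C)[C@@H](O[Si](C)(C)C(C)(C)C)C/C=C(\I)CO[Si](C)(C)C(C)(C)C | intermediate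
22 | 11β,12β-epoxide of 21 (oxirane cis to the C15 methyl, trans to the C14 silyloxy group) | O=C1[C@@]2(C)O[C@H]2C[C@H](O[Si](C)(C)C(C)(C)C)[C@]1(C)[C@@H](O[Si](C)(C)C(C)(C)C)C/C=C(\I)CO[Si](C)(C)C(C)(C)C | intermediate
23 | hydrazone of 22 | NN=C1[C@@]2(C)O[C@H]2C[C@H](O[Si](C)(C)C(C)(C)C)[C@]1(C)[C@@H](O[Si](C)(C)C(C)(C)C)C/C=C(\I)CO[Si](C)(C)C(C)(C)C | intermediate
24 | (5S)-5-(TBSO)-4-[(1S,3Z)-1,5-bis(TBSO)-4-iodopent-3-en-1-yl]-2,4-dimethylcyclohex-2-en-1-ol, C12 hydroxyl β (cis to the C15 methyl) | C1=C(C)[C@@H](O)C[C@H](O[Si](C)(C)C(C)(C)C)[C@]1(C)[C@@H](O[Si](C)(C)C(C)(C)C)C/C=C(\I)CO[Si](C)(C)C(C)(C)C | intermediate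
25 | (tert-butyldimethylsilyloxy)acetic acid | CC(C)(C)[Si](C)(C)OCC(=O)O | starting material
26 | O-acylisourea from 25 and dicyclohexylcarbodiimide | CC(C)(C)[Si](C)(C)OCC(=O)OC(=NC1CCCCC1)NC1CCCCC1 | intermediate
27 | (tert-butyldimethylsilyloxy)acetate ester of 24 | C1=C(C)[C@@H](OC(=O)CO[Si](C)(C)C(C)(C)C)C[C@H](O[Si](C)(C)C(C)(C)C)[C@]1(C)[C@@H](O[Si](C)(C)C(C)(C)C)C/C=C(\I)CO[Si](C)(C)C(C)(C)C | intermediate
28 | trimethylsilyl ketene acetal of 27 (E isomer drawn; the Z isomer leads to the same acid) | C1=C(C)[C@@H](O/C(O[Si](C)(C)C)=C\O[Si](C)(C)C(C)(C)C)C[C@H](O[Si](C)(C)C(C)(C)C)[C@]1(C)[C@@H](O[Si](C)(C)C(C)(C)C)C/C=C(\I)CO[Si](C)(C)C(C)(C)C | intermediate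
29 | trimethylsilyl ester of 30 | C[Si](C)(C)OC(=O)[C@@H](O[Si](C)(C)C(C)(C)C)[C@H]1C(C)=CC[C@H](O[Si](C)(C)C(C)(C)C)[C@]1(C)[C@@H](O[Si](C)(C)C(C)(C)C)C/C=C(\I)CO[Si](C)(C)C(C)(C)C | intermediate
30 | (2S)-2-(TBSO)-2-[(1S,5S)-5-(TBSO)-6-[(1S,3Z)-1,5-bis(TBSO)-4-iodopent-3-en-1-yl]-2,6-dimethylcyclohex-2-en-1-yl]acetic acid (C9 branch cis to the C15 methyl) | OC(=O)[C@@H](O[Si](C)(C)C(C)(C)C)[C@H]1C(C)=CC[C@H](O[Si](C)(C)C(C)(C)C)[C@]1(C)[C@@H](O[Si](C)(C)C(C)(C)C)C/C=C(\I)CO[Si](C)(C)C(C)(C)C | intermediate
31 | acyl imidazolide of 30 | O=C(n1ccnc1)[C@@H](O[Si](C)(C)C(C)(C)C)[C@H]1C(C)=CC[C@H](O[Si](C)(C)C(C)(C)C)[C@]1(C)[C@@H](O[Si](C)(C)C(C)(C)C)C/C=C(\I)CO[Si](C)(C)C(C)(C)C | intermediate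
32 | N-methoxy-N-methylamide of 30 | CON(C)C(=O)[C@@H](O[Si](C)(C)C(C)(C)C)[C@H]1C(C)=CC[C@H](O[Si](C)(C)C(C)(C)C)[C@]1(C)[C@@H](O[Si](C)(C)C(C)(C)C)C/C=C(\I)CO[Si](C)(C)C(C)(C)C | intermediate
33 | acetylene | C#C | starting material
34 | hexamethyldistannane | C[Sn](C)(C)[Sn](C)(C)C | starting material
35 | (Z)-1,2-bis(trimethylstannyl)ethene | C[Sn](C)(C)/C=C\[Sn](C)(C)C | intermediate
36 | (1Z,4S)-4-(TBSO)-4-[ring A as in 30]-1-(trimethylstannyl)but-1-en-3-one | C[Sn](C)(C)/C=C\C(=O)[C@@H](O[Si](C)(C)C(C)(C)C)[C@H]1C(C)=CC[C@H](O[Si](C)(C)C(C)(C)C)[C@]1(C)[C@@H](O[Si](C)(C)C(C)(C)C)C/C=C(\I)CO[Si](C)(C)C(C)(C)C | intermediate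
37 | tert-butyl propanoate | CCC(=O)OC(C)(C)C | starting material
38 | tert-butyl (2R,3S,4Z)-3-hydroxy-2-methyl-3-[(S)-(TBSO)(ring A as in 30)methyl]-5-(trimethylstannyl)pent-4-enoate (seco precursor; C5 iodide, C6 stannane) | C[Sn](C)(C)/C=C\[C@@](O)([C@@H](C)C(=O)OC(C)(C)C)[C@@H](O[Si](C)(C)C(C)(C)C)[C@H]1C(C)=CC[C@H](O[Si](C)(C)C(C)(C)C)[C@]1(C)[C@@H](O[Si](C)(C)C(C)(C)C)C/C=C(\I)CO[Si](C)(C)C(C)(C)C | intermediate
39 | ten-membered ring-cis,cis 4,6-diene: 8-hydroxy, 2,9,14,16-tetrakis(TBSO), C19 tert-butyl ester | C1/C=C(CO[Si](C)(C)C(C)(C)C)\C=C/[C@@](O)([C@@H](C)C(=O)OC(C)(C)C)[C@@H](O[Si](C)(C)C(C)(C)C)[C@H]2C(C)=CC[C@H](O[Si](C)(C)C(C)(C)C)[C@]2(C)[C@H]1O[Si](C)(C)C(C)(C)C | intermediate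
40 | 2,9,14,16-tetraol of 39 | C1/C=C(CO)\C=C/[C@@](O)([C@@H](C)C(=O)OC(C)(C)C)[C@@H](O)[C@H]2C(C)=CC[C@H](O)[C@]2(C)[C@H]1O | intermediate
41 | 2,9,14,16-tetraacetate: ring-cis,cis (4E,6Z) 4,6-diene with the C8 carbinol and the C19 tert-butyl ester | C1/C=C(COC(C)=O)\C=C/[C@@](O)([C@@H](C)C(=O)OC(C)(C)C)[C@@H](OC(C)=O)[C@H]2C(C)=CC[C@H](OC(C)=O)[C@]2(C)[C@H]1OC(C)=O | intermediate
42 | (4S,7S)-4,7-endoperoxide of 41, (5Z), both oxygens on the face of the C8 hydroxyl | C1[C@@H]2OO[C@@H](C=C2COC(C)=O)[C@@](O)([C@@H](C)C(=O)OC(C)(C)C)[C@@H](OC(C)=O)[C@H]3C(C)=CC[C@H](OC(C)=O)[C@]3(C)[C@H]1OC(C)=O | intermediate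
43 | (4S,7S)-4,7-diol, (5Z), C19 tert-butyl ester | C1[C@H](O)/C(COC(C)=O)=C\[C@H](O)[C@@](O)([C@@H](C)C(=O)OC(C)(C)C)[C@@H](OC(C)=O)[C@H]2C(C)=CC[C@H](OC(C)=O)[C@]2(C)[C@H]1OC(C)=O | intermediate
44 | C19 carboxylic acid of 43 (hydroxy acid) | C1[C@H](O)/C(COC(C)=O)=C\[C@H](O)[C@@](O)([C@@H](C)C(=O)O)[C@@H](OC(C)=O)[C@H]2C(C)=CC[C@H](OC(C)=O)[C@]2(C)[C@H]1OC(C)=O | intermediate
45 | 4-epi-47 (lactone closed; 4S) | CC(=O)OC/C1=C/[C@@H]2OC(=O)[C@H](C)[C@@]2(O)[C@@H](OC(C)=O)[C@H]2C(C)=CC[C@H](OC(C)=O)[C@]2(C)[C@@H](OC(C)=O)C[C@@H]1O | intermediate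
46 | 4-O-chloroacetyl derivative of 47 (4R) | CC(=O)OC/C1=C/[C@@H]2OC(=O)[C@H](C)[C@@]2(O)[C@@H](OC(C)=O)[C@H]2C(C)=CC[C@H](OC(C)=O)[C@]2(C)[C@@H](OC(C)=O)C[C@H]1OC(=O)CCl | intermediate
47 | CNP0226727.2, (1R,2S,4R,5Z,7S,8S,9S,10S,14S,17R) | CC(=O)OC/C1=C/[C@@H]2OC(=O)[C@H](C)[C@@]2(O)[C@@H](OC(C)=O)[C@H]2C(C)=CC[C@H](OC(C)=O)[C@]2(C)[C@@H](OC(C)=O)C[C@H]1O | target

## Step count and the least certain steps

Total: 30 steps. Longest linear sequence: 29 steps from 1 (steps 1–19 and 21–30); step 20 is a one-step side branch.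

**Step 26 (key step).** A cis,cis-1,3-diene in a ten-membered ring is twisted out of the s-cis plane, so the cycloaddition may be slowed. Ene hydroperoxidation at C11=C12 or at the diene termini, and attack on the face away from the C8 hydroxyl, could then take over. Fallback, setting out from 41: VO(acac)2 and t-BuOOH should epoxidise the C6=C7 olefin on the face of the allylic C8 hydroxyl (hydroxyl-directed epoxidation) to give the 6,7-epoxide F1. Pd(PPh3)4 with chloroacetic acid should then open the vinyl epoxide through a π-allyl complex and add the carboxylate at C4 with overall retention (1,4-cis addition), moving the olefin to C5=C6 and giving the cis-4-chloroacetoxy-7-ol F2. Thiourea with NaHCO3 removes the chloroacetate, and the route is rejoined at diol 43.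

**Step 23 (Stille ring closure).** Closure of a ten-membered ring holding two cis olefins next to a ring fusion may be slower than oligomerisation, protodestannylation or homocoupling. Fallback, setting out from 38: the ring is closed at C6=C7 by metathesis instead. Brief treatment with CF3CO2H (1 equiv, CH2Cl2, −20 °C) removes the stannyl group and gives the vinyl carbinol F3. Intermolecular Stille coupling of its C5 iodide with tributyl(vinyl)stannane (Pd2(dba)3, AsPh3) gives the 5-vinyl triene F4. Ring-closing metathesis with the second-generation Grubbs catalyst RuCl2(=CHPh)(H2IMes)(PCy3) at high dilution joins the two terminal vinyl groups with loss of ethene; a ten-membered ring favours the cis olefin. The route is rejoined at 39.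

**Step 22 (aldol).** Simple diastereoselection at C17 may erode if the enolate geometry is not clean or if DMPU loosens the closed transition state, and some 1,4-addition to the enone may occur. Fallback, setting out from 36: the aldol is run with the ordinary (E)-enolate (LiN(iPr)2, THF, no cosolvent), which by the same chair model should give the 17-epimer F5 with C8 unchanged. F5 is then converted to its alkoxide–enolate dianion (LiN(iPr)2, 2.2 equiv) and protonated at −78 °C. In the lithium-chelated dianion the proton should enter anti to the bulky C9 group, which leaves the methyl cis to C9, and the route is rejoined at 38.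

**Step 18 (Ireland–Claisen).** The new bond forms next to quaternary C1, so the rearrangement may be slow enough for the ketene acetal to decompose. Competing chair and boat transition states may also erode the C9 configuration. Fallback, setting out from 24: a Johnson–Claisen rearrangement (CH3C(OEt)3, cat. EtCO2H, 140 °C) forms the C9–C10 bond with the same suprafacial control at C10 and gives the ethyl ester F6. LiOH hydrolysis gives the acid F7. Acylation of lithiated (S)-4-benzyl-1,3-oxazolidin-2-one through the pivalic mixed anhydride gives the imide F8. Auxiliary-controlled enolate hydroxylation (NaN(SiMe3)2, then 2-(phenylsulfonyl)-3-phenyloxaziridine) should give the (9S) α-hydroxy imide F9. AlMe3 with MeNH(OMe)·HCl converts it to the α-hydroxy Weinreb amide F10, and silylation with TBSOTf rejoins the route at 32.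

**Step 28 (acidolysis and lactonisation).** While the tert-butyl ester is cleaved, the acid may ionise the allylic C4 hydroxyl (allylic transposition, elimination) or promote acetyl migration. Fallback, setting out from 43: Me3SiOSO2CF3 with 2,6-lutidine converts the tert-butyl ester to a silyl ester under non-protic conditions and silylates the three hydroxyls, giving the tetrakis(trimethylsilyl) compound F11. Methanolysis with citric acid releases hydroxy acid 44, and carbodiimide lactonisation (EDC·HCl, DMAP) rejoins the route at 45.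

## Further compounds

F1 | step 26 | 6,7-epoxide of 41 (oxirane on the face of the C8 hydroxyl) | C1/C=C(COC(C)=O)\[C@@H]2O[C@@H]2[C@@](O)([C@@H](C)C(=O)OC(C)(C)C)[C@@H](OC(C)=O)[C@H]3C(C)=CC[C@H](OC(C)=O)[C@]3(C)[C@H]1OC(C)=O
F2 | step 26 | 4-O-chloroacetyl derivative of 43 (cis-4-chloroacetoxy-7-ol) | C1[C@H](OC(=O)CCl)/C(COC(C)=O)=C\[C@H](O)[C@@](O)([C@@H](C)C(=O)OC(C)(C)C)[C@@H](OC(C)=O)[C@H]2C(C)=CC[C@H](OC(C)=O)[C@]2(C)[C@H]1OC(C)=O
F3 | step 23 | destannylated vinyl carbinol of 38 | C=C[C@@](O)([C@@H](C)C(=O)OC(C)(C)C)[C@@H](O[Si](C)(C)C(C)(C)C)[C@H]1C(C)=CC[C@H](O[Si](C)(C)C(C)(C)C)[C@]1(C)[C@@H](O[Si](C)(C)C(C)(C)C)C/C=C(\I)CO[Si](C)(C)C(C)(C)C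
F4 | step 23 | 5-vinyl triene (vinyl in place of iodine in F3) | C=C[C@@](O)([C@@H](C)C(=O)OC(C)(C)C)[C@@H](O[Si](C)(C)C(C)(C)C)[C@H]1C(C)=CC[C@H](O[Si](C)(C)C(C)(C)C)[C@]1(C)[C@@H](O[Si](C)(C)C(C)(C)C)C/C=C(\C=C)CO[Si](C)(C)C(C)(C)C
F5 | step 22 | 17-epimer of 38 | C[Sn](C)(C)/C=C\[C@@](O)([C@H](C)C(=O)OC(C)(C)C)[C@@H](O[Si](C)(C)C(C)(C)C)[C@H]1C(C)=CC[C@H](O[Si](C)(C)C(C)(C)C)[C@]1(C)[C@@H](O[Si](C)(C)C(C)(C)C)C/C=C(\I)CO[Si](C)(C)C(C)(C)C
F6 | step 18 | ethyl ester from the Johnson–Claisen rearrangement of 24 (C9 methylene) | CCOC(=O)C[C@H]1C(C)=CC[C@H](O[Si](C)(C)C(C)(C)C)[C@]1(C)[C@@H](O[Si](C)(C)C(C)(C)C)C/C=C(\I)CO[Si](C)(C)C(C)(C)C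
F7 | step 18 | carboxylic acid of F6 | OC(=O)C[C@H]1C(C)=CC[C@H](O[Si](C)(C)C(C)(C)C)[C@]1(C)[C@@H](O[Si](C)(C)C(C)(C)C)C/C=C(\I)CO[Si](C)(C)C(C)(C)C
F8 | step 18 | N-acyl (S)-4-benzyl-1,3-oxazolidin-2-one of F7 | O=C1OC[C@H](Cc2ccccc2)N1C(=O)C[C@H]1C(C)=CC[C@H](O[Si](C)(C)C(C)(C)C)[C@]1(C)[C@@H](O[Si](C)(C)C(C)(C)C)C/C=C(\I)CO[Si](C)(C)C(C)(C)C
F9 | step 18 | (9S) α-hydroxy imide | O=C1OC[C@H](Cc2ccccc2)N1C(=O)[C@@H](O)[C@H]1C(C)=CC[C@H](O[Si](C)(C)C(C)(C)C)[C@]1(C)[C@@H](O[Si](C)(C)C(C)(C)C)C/C=C(\I)CO[Si](C)(C)C(C)(C)C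
F10 | step 18 | (9S) α-hydroxy N-methoxy-N-methylamide | CON(C)C(=O)[C@@H](O)[C@H]1C(C)=CC[C@H](O[Si](C)(C)C(C)(C)C)[C@]1(C)[C@@H](O[Si](C)(C)C(C)(C)C)C/C=C(\I)CO[Si](C)(C)C(C)(C)C
F11 | step 28 | 4,7,8-tris(trimethylsilyl) ether trimethylsilyl ester of 44 | C1[C@H](O[Si](C)(C)C)/C(COC(C)=O)=C\[C@H](O[Si](C)(C)C)[C@@](O[Si](C)(C)C)([C@@H](C)C(=O)O[Si](C)(C)C)[C@@H](OC(C)=O)[C@H]2C(C)=CC[C@H](OC(C)=O)[C@]2(C)[C@H]1OC(C)=O
A1 | alternative 1 | ten-membered (E)-8-ene as its C4 trimethylsilyl enol ether | CC(C)(C)[Si](C)(C)OC/C1=C(/O[Si](C)(C)C)C[C@H](O[Si](C)(C)C(C)(C)C)[C@@]2(C)[C@@H](O[Si](C)(C)C(C)(C)C)CC=C(C)[C@@H]2/C=C(\[C@@H](C)CO[Si](C)(C)C(C)(C)C)CC1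
A2 | alternative 2 | lactone-fused bicycle with C9 and C16 triethylsilyl and C4 tert-butyldimethylsilyl ethers | CC[Si](CC)(CC)OC/C1=C/[C@@H]2OC(=O)[C@H](C)[C@@]2(O)[C@@H](O[Si](CC)(CC)CC)[C@H]2C(C)=CC[C@H](OC(C)=O)[C@]2(C)[C@@H](OC(C)=O)C[C@H]1O[Si](C)(C)C(C)(C)C
A3 | alternative 3 | bicyclic 2-hydroxy lactone with C14 triethylsilyl and C4 tert-butyldimethylsilyl ethers | CC(=O)OC/C1=C/[C@@H]2OC(=O)[C@H](C)[C@@]2(O)[C@@H](OC(C)=O)[C@H]2C(C)=CC[C@H](O[Si](CC)(CC)CC)[C@]2(C)[C@@H](O)C[C@H]1O[Si](C)(C)C(C)(C)C
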